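Retrosynthesis: acid removes the three MOM ethers and a tert-butyl ester; the lactone is cut at C8a–C1 and C1–O2 (CO out) to a C3 carbinol; the carbinol goes back to a ketone; the Cβ ester goes back to the C2 carbonyl of a 2-pyrone; the pyrone is cut at C4–Cα into an arylpyruvate and dimethyl acetylenedicarboxylate; the arylpyruvate is cut at C4a–C4.
Feature used: C1 joins O2 to C8a, and C8a is the only hydrogen-bearing carbon of ring A next to C4a; it lies five atoms from the C3 hydroxyl oxygen, para to the C6 oxygen and ortho to the C8 oxygen, so palladium held on that hydroxyl can reach and palladate it.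
Forward: ring A is bought as 3-bromo-4,5-dihydroxybenzaldehyde and given its third oxygen; the chain is joined at C4a–C4 (glycidate opening), then C4–Cα (pyrone annulation, a temporary ring), the pyrone is reopened so that the three carboxyls differ, and the lactone ring closes last.
Stereochemistry: the alkene geometry is fixed in the pyrone and kept on opening; C3 (S) and C4 (R) are set together in one asymmetric transfer hydrogenation with dynamic kinetic resolution (catalyst sets C3, Felkin–Anh matching selects C4).
Change of ester: the Cβ carboxyl is carried as a tert-butyl ester, not a primary ester, so that the free C3 hydroxyl cannot close a δ-lactone onto it before or during the carbonylation.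

Key step: step 9

Remark on locants: C1, O2, C3, C4, C4a, C5–C8 and C8a are those of the isochroman-1-one; Cα is the alkene carbon on C4 and Cβ its CH neighbour; the same labels are used for the open-chain precursors (C3 and C4 are C5 and C4 of the hex-2-enedioate names).
Remark on step 8: the catalyst enantiomer that leads to 14 is assigned by a test reduction.

Step 1
Reactants: 1 3-bromo-4,5-dihydroxybenzaldehyde
Product: 2 3-bromo-4,5-bis(methoxymethoxy)benzaldehyde
Conditions: MOMCl, i-Pr2NEt, CH2Cl2, 0 °C to rt
Reagents that add atoms: chloromethyl methyl ether, COCCl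
Why: O-alkylation of both phenols by the reactive α-chloro ether (Williamson type) gives acetal ethers that should survive the peracid, Grignard, amine, hydride and palladium steps and fall to acid at the end.

Step 2
Reactants: 2 3-bromo-4,5-bis(methoxymethoxy)benzaldehyde
Product: 4 3-bromo-4,5-bis(methoxymethoxy)phenol, via aryl formate 3 (not isolated)
Conditions: mCPBA, CH2Cl2, 0 °C to rt; then MeOH, Et3N (cat.), rt
Reagents that add atoms: 3-chloroperoxybenzoic acid, OOC(=O)c1cccc(Cl)c1
Why: Baeyer–Villiger (Dakin-type) oxidation, in which the electron-rich aryl group with its para oxygen migrates, turns the aldehyde into a formate that methanol cleaves, so the third oxygen is placed meta to bromine with no regiochemical choice.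

Step 3
Reactants: 4 3-bromo-4,5-bis(methoxymethoxy)phenol
Product: 5 1-bromo-2,3,5-tris(methoxymethoxy)benzene
Conditions: MOMCl, i-Pr2NEt, CH2Cl2, 0 °C to rt
Reagents that add atoms: chloromethyl methyl ether, COCCl
Why: the same Williamson-type O-alkylation of the remaining phenol gives the fully protected aryl bromide.

Step 4
Reactants: 5 1-bromo-2,3,5-tris(methoxymethoxy)benzene; 6 methyl oxirane-2-carboxylate (racemic methyl glycidate)
Product: 8 methyl 2-hydroxy-3-[2,3,5-tris(methoxymethoxy)phenyl]propanoate (racemic), via arylmagnesium bromide 7 (not isolated)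
Conditions: Mg, THF, 45 °C; then CuI (10 mol %), 6, THF, −30 °C
Reagents that add atoms: magnesium, [Mg] (held in 7 only)
Why: Grignard formation followed by copper-catalysed SN2 opening of the glycidic ester at its unsubstituted carbon, which at −30 °C should outrun addition to the ester, makes the C4a–C4 bond; the carbinol centre is racemic and is erased in step 5.

Step 5
Reactants: 8 methyl 2-hydroxy-3-[2,3,5-tris(methoxymethoxy)phenyl]propanoate
Product: 9 methyl 2-oxo-3-[2,3,5-tris(methoxymethoxy)phenyl]propanoate
Conditions: Dess–Martin periodinane, CH2Cl2, 0 °C to rt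
Reagents that add atoms: none
Why: Dess–Martin oxidation of the secondary α-hydroxy ester to the α-keto ester runs without base, so the enolisable arylpyruvate is not exposed to aldol self-condensation.

Step 6
Reactants: 9 methyl 2-oxo-3-[2,3,5-tris(methoxymethoxy)phenyl]propanoate; 10 dimethyl but-2-ynedioate
Product: 12 dimethyl 2-oxo-5-[2,3,5-tris(methoxymethoxy)phenyl]-2H-pyran-4,6-dicarboxylate, via Michael adduct 11 (not isolated)
Conditions: DABCO (20 mol %), PhMe, 0 °C to rt; then 4 Å MS, 100 °C
Reagents that add atoms: none
Why: amine-catalysed Michael addition of the enolised arylpyruvate through its benzylic carbon to the acetylenic diester makes C4–Cα, and on heating the enol oxygen acylates itself on the Cβ ester that lies cis to C4 with loss of methanol (the known 2-pyrone annulation of active-methylene ketones with acetylenedicarboxylates), the other alkene isomer feeding in through the extended enol.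

Step 7
Reactants: 12 dimethyl 2-oxo-5-[2,3,5-tris(methoxymethoxy)phenyl]-2H-pyran-4,6-dicarboxylate
Product: 13 1-tert-butyl 6-methyl (2E)-3-(methoxycarbonyl)-5-oxo-4-[2,3,5-tris(methoxymethoxy)phenyl]hex-2-enedioate (racemic)
Conditions: LiOt-Bu (1.1 equiv), THF, −40 to 0 °C; then AcOH
Reagents that add atoms: lithium tert-butoxide, [Li+].CC(C)(C)[O-]
Why: addition–elimination of tert-butoxide at the enol-lactone carbonyl, the least hindered acyl group and the only one whose tetrahedral adduct can expel a stabilised α-keto ester enolate, opens the ring irreversibly to an anion that resists further alkoxide attack, so only the Cβ carboxyl becomes the tert-butyl ester and the alkene keeps the ring-imposed geometry, which is also the more stable fumarate-type one.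

Step 8
Reactants: 13 1-tert-butyl 6-methyl (2E)-3-(methoxycarbonyl)-5-oxo-4-[2,3,5-tris(methoxymethoxy)phenyl]hex-2-enedioate
Product: 14 1-tert-butyl 6-methyl (2E,4R,5S)-5-hydroxy-3-(methoxycarbonyl)-4-[2,3,5-tris(methoxymethoxy)phenyl]hex-2-enedioate
Conditions: RuCl(TsDPEN)(p-cymene) (2 mol %, the enantiomer that sets C3 as S), HCO2H/Et3N (5:2), DMF, 25 °C
Reagents that add atoms: none
Why: Noyori–Ikariya asymmetric transfer hydrogenation with dynamic kinetic resolution, as known for β-aryl α-keto esters, in which C4 (flanked by ketone, aryl and alkene) racemises through the enol under Et3N while the catalyst delivers hydride to one ketone face to set C3 as S and, through a Felkin–Anh arrangement with the aryl group anti to the incoming hydride, reduces the (4R)-ketone faster, which should give the syn (3S,4R) hydroxy ester.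

Step 9
Reactants: 14 1-tert-butyl 6-methyl (2E,4R,5S)-5-hydroxy-3-(methoxycarbonyl)-4-[2,3,5-tris(methoxymethoxy)phenyl]hex-2-enedioate
Product: 15 4-tert-butyl 1-methyl (2E)-2-[(3S,4R)-3-(methoxycarbonyl)-5,6,8-tris(methoxymethoxy)-1-oxo-3,4-dihydro-1H-isochromen-4-yl]but-2-enedioate
Conditions: Pd(OAc)2 (10 mol %), N-(menthyloxycarbonyl)-L-leucine (20 mol %), AgOAc (3 equiv), Li2CO3 (1 equiv), CO (1 atm), ClCH2CH2Cl, 100 °C
Reagents that add atoms: carbon monoxide, [C-]#[O+]
Why: The C3 hydroxyl binds divalent palladium and carboxylate-assisted concerted metalation–deprotonation at C8a gives a six-membered oxapalladacycle; CO inserts into the aryl–palladium bond, C–O reductive elimination from the acyl(alkoxo)palladium releases the lactone, and AgOAc returns zerovalent palladium to the divalent state. The closest known reaction is the hydroxyl-directed ortho C–H carbonylation of 2-arylethanols to isochroman-1-ones with divalent palladium, an N-protected amino acid ligand, a silver oxidant and CO. The one ring formed is the six-membered lactone, closed by bond formation between the acyl carbon and the tethered oxygen (formally 6-exo-trig at the acyl carbon), with C8a–C1 and C1–O2 as the two new bonds. No stereocentre is made, and C3 and C4 should stay as set because no base able to remove their hydrogens is present. Site selectivity for C8a over C7 comes from the six-membered chelate that only C8a can form and from C8a being para to the C6 oxygen and ortho to the C8 oxygen, the site at which a 1,2,4-trioxygenated ring is attacked by electrophiles. The hydroxyl must also stay free and unoxidised: the tert-butyl ester at Cβ resists δ-lactonisation, the γ-lactone onto the Cα ester is held back by 1,3-allylic strain between the alkylidene ester and the aryl-bearing C4, and β-hydride loss from the palladium alkoxide is slowed by the electron-poor carbinol C–H next to the ester.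

Step 10
Reactants: 15 4-tert-butyl 1-methyl (2E)-2-[(3S,4R)-3-(methoxycarbonyl)-5,6,8-tris(methoxymethoxy)-1-oxo-3,4-dihydro-1H-isochromen-4-yl]but-2-enedioate
Product: 16 (2E)-4-methoxy-4-oxo-3-[(3S,4R)-5,6,8-trihydroxy-3-(methoxycarbonyl)-1-oxo-3,4-dihydro-1H-isochromen-4-yl]but-2-enoic acid
Conditions: CF3CO2H/CH2Cl2/H2O (10:10:1), 0 °C to rt, argon
Reagents that add atoms: none
Why: acidolysis cleaves the three aryl methoxymethyl acetals through oxocarbenium ions and the tert-butyl ester through the tert-butyl cation, while the methyl esters and the lactone are inert and, with no base present, C4 can neither epimerise nor expel O2.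

Compound list
1 | 3-bromo-4,5-dihydroxybenzaldehyde | O=Cc1cc(O)c(O)c(Br)c1 | starting material
2 | 3-bromo-4,5-bis(methoxymethoxy)benzaldehyde | O=Cc1cc(OCOC)c(OCOC)c(Br)c1 | intermediate
3 | 3-bromo-4,5-bis(methoxymethoxy)phenyl formate (not isolated) | O=COc1cc(OCOC)c(OCOC)c(Br)c1 | intermediate
4 | 3-bromo-4,5-bis(methoxymethoxy)phenol | Oc1cc(OCOC)c(OCOC)c(Br)c1 | intermediate
5 | 1-bromo-2,3,5-tris(methoxymethoxy)benzene | COCOc1cc(OCOC)c(OCOC)c(Br)c1 | intermediate
6 | methyl oxirane-2-carboxylate (racemic) | COC(=O)C1CO1 | starting material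
7 | [2,3,5-tris(methoxymethoxy)phenyl]magnesium bromide (not isolated) | COCOc1cc(OCOC)c(OCOC)c([Mg]Br)c1 | intermediate
8 | methyl 2-hydroxy-3-[2,3,5-tris(methoxymethoxy)phenyl]propanoate (racemic) | COC(=O)C(O)Cc1cc(OCOC)cc(OCOC)c1OCOC | intermediate
9 | methyl 2-oxo-3-[2,3,5-tris(methoxymethoxy)phenyl]propanoate (keto form drawn) | COC(=O)C(=O)Cc1cc(OCOC)cc(OCOC)c1OCOC | intermediate
10 | dimethyl but-2-ynedioate | COC(=O)C#CC(=O)OC | starting material
11 | 1,6-dimethyl 3-(methoxycarbonyl)-5-oxo-4-[2,3,5-tris(methoxymethoxy)phenyl]hex-2-enedioate (E/Z mixture, racemic, not isolated) | COC(=O)C=C(C(=O)OC)C(c1cc(OCOC)cc(OCOC)c1OCOC)C(=O)C(=O)OC | intermediate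
12 | dimethyl 2-oxo-5-[2,3,5-tris(methoxymethoxy)phenyl]-2H-pyran-4,6-dicarboxylate | COC(=O)C1=CC(=O)OC(C(=O)OC)=C1c2cc(OCOC)cc(OCOC)c2OCOC | intermediate
13 | 1-tert-butyl 6-methyl (2E)-3-(methoxycarbonyl)-5-oxo-4-[2,3,5-tris(methoxymethoxy)phenyl]hex-2-enedioate (racemic, keto form drawn) | COC(=O)/C(=C/C(=O)OC(C)(C)C)C(c1cc(OCOC)cc(OCOC)c1OCOC)C(=O)C(=O)OC | intermediate
14 | 1-tert-butyl 6-methyl (2E,4R,5S)-5-hydroxy-3-(methoxycarbonyl)-4-[2,3,5-tris(methoxymethoxy)phenyl]hex-2-enedioate | COC(=O)/C(=C/C(=O)OC(C)(C)C)[C@@H](c1cc(OCOC)cc(OCOC)c1OCOC)[C@H](O)C(=O)OC | intermediate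
15 | 4-tert-butyl 1-methyl (2E)-2-[(3S,4R)-3-(methoxycarbonyl)-5,6,8-tris(methoxymethoxy)-1-oxo-3,4-dihydro-1H-isochromen-4-yl]but-2-enedioate | COC(=O)/C(=C/C(=O)OC(C)(C)C)[C@H]1c2c(OCOC)c(OCOC)cc(OCOC)c2C(=O)O[C@@H]1C(=O)OC | intermediate
16 | (2E)-4-methoxy-4-oxo-3-[(3S,4R)-5,6,8-trihydroxy-3-(methoxycarbonyl)-1-oxo-3,4-dihydro-1H-isochromen-4-yl]but-2-enoic acid | COC(=O)/C(=C/C(=O)O)[C@H]1c2c(O)c(O)cc(O)c2C(=O)O[C@@H]1C(=O)OC | target

Total step count: 10. Longest linear sequence: 10 steps (1 to 16); 6 and 10 are bought.

Steps most likely to fail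

Step 9, C–H carbonylation. Palladation at C8a may be slow because an α-hydroxy ester is a weak donor; meanwhile the palladium alkoxide may lose β-hydride (oxidation back to the keto ester), or the hydroxyl may acylate itself on the Cα methyl ester at 100 °C. The fallback sets out from 14. Iodination with N-iodosuccinimide in MeCN at 0 °C should go to C8a (para to the C6 oxygen; C7 lies between two MOM ethers) and give 1-tert-butyl 6-methyl (2E,4S,5S)-5-hydroxy-4-[2-iodo-3,5,6-tris(methoxymethoxy)phenyl]-3-(methoxycarbonyl)hex-2-enedioate F1. Its spatial arrangement is that of 14; the C4 descriptor changes only because iodine raises the rank of the aryl group. Carbonylative lactonisation of the iodide with Pd(OAc)2/Xantphos, CO (1 atm) and Et3N in toluene at 70 °C (oxidative addition of zerovalent palladium, CO insertion, capture of the acylpalladium by the hydroxyl) then gives 15, where the route is rejoined. The same two bonds form, at lower temperature and without an oxidant.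

Step 8, transfer hydrogenation with dynamic resolution. The alkenyl group may take the place anti to hydride in place of the aryl group (wrong C4 epimer), the Cα=Cβ double bond may drift into conjugation with the ketone under Et3N, or the new hydroxyl may lactonise. The fallback sets out from 13. Substrate-controlled reduction with NaBH4 in MeOH/THF at −78 °C (Felkin–Anh, no amine base) should give the racemic syn alcohol, that is 14 together with its enantiomer 1-tert-butyl 6-methyl (2E,4S,5R)-5-hydroxy-3-(methoxycarbonyl)-4-[2,3,5-tris(methoxymethoxy)phenyl]hex-2-enedioate F2. The two are separated by preparative chromatography on a chiral stationary phase; 14 rejoins the route, and F2 is returned to 13 by Dess–Martin oxidation for another pass.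

Step 7, tert-butoxide opening of the pyrone. The hindered alkoxide may add too slowly at C2, so that exchange at the methyl esters competes. The fallback sets out from 12 and opens the enol lactone by nucleophilic catalysis with a primary alcohol. 2-(Trimethylsilyl)ethanol, DMAP (20 mol %) and Et3N in THF at 40 °C, then AcOH, should give 6-methyl 1-[2-(trimethylsilyl)ethyl] (2E)-3-(methoxycarbonyl)-5-oxo-4-[2,3,5-tris(methoxymethoxy)phenyl]hex-2-enedioate F3. The transfer hydrogenation of step 8 then gives 6-methyl 1-[2-(trimethylsilyl)ethyl] (2E,4R,5S)-5-hydroxy-3-(methoxycarbonyl)-4-[2,3,5-tris(methoxymethoxy)phenyl]hex-2-enedioate F4. The carbonylation of step 9 gives 1-methyl 4-[2-(trimethylsilyl)ethyl] (2E)-2-[(3S,4R)-3-(methoxycarbonyl)-5,6,8-tris(methoxymethoxy)-1-oxo-3,4-dihydro-1H-isochromen-4-yl]but-2-enedioate F5. Trifluoroacetic acid as in step 10 removes the MOM ethers and the silylethyl ester and gives 16, where the route is rejoined. A primary ester is open to δ-lactonisation by the C3 hydroxyl, so F4 is carried on without storage and carbonylated at the lowest workable temperature.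

Further compounds
F1 | step 9 | 1-tert-butyl 6-methyl (2E,4S,5S)-5-hydroxy-4-[2-iodo-3,5,6-tris(methoxymethoxy)phenyl]-3-(methoxycarbonyl)hex-2-enedioate | COC(=O)/C(=C/C(=O)OC(C)(C)C)[C@@H](c1c(I)c(OCOC)cc(OCOC)c1OCOC)[C@H](O)C(=O)OC
F2 | step 8 | 1-tert-butyl 6-methyl (2E,4S,5R)-5-hydroxy-3-(methoxycarbonyl)-4-[2,3,5-tris(methoxymethoxy)phenyl]hex-2-enedioate (enantiomer of 14) | COC(=O)/C(=C/C(=O)OC(C)(C)C)[C@H](c1cc(OCOC)cc(OCOC)c1OCOC)[C@@H](O)C(=O)OC
F3 | step 7 | 6-methyl 1-[2-(trimethylsilyl)ethyl] (2E)-3-(methoxycarbonyl)-5-oxo-4-[2,3,5-tris(methoxymethoxy)phenyl]hex-2-enedioate (racemic) | COC(=O)/C(=C/C(=O)OCC[Si](C)(C)C)C(c1cc(OCOC)cc(OCOC)c1OCOC)C(=O)C(=O)OC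
F4 | step 7 | 6-methyl 1-[2-(trimethylsilyl)ethyl] (2E,4R,5S)-5-hydroxy-3-(methoxycarbonyl)-4-[2,3,5-tris(methoxymethoxy)phenyl]hex-2-enedioate | COC(=O)/C(=C/C(=O)OCC[Si](C)(C)C)[C@@H](c1cc(OCOC)cc(OCOC)c1OCOC)[C@H](O)C(=O)OC
F5 | step 7 | 1-methyl 4-[2-(trimethylsilyl)ethyl] (2E)-2-[(3S,4R)-3-(methoxycarbonyl)-5,6,8-tris(methoxymethoxy)-1-oxo-3,4-dihydro-1H-isochromen-4-yl]but-2-enedioate | COC(=O)/C(=C/C(=O)OCC[Si](C)(C)C)[C@H]1c2c(OCOC)c(OCOC)cc(OCOC)c2C(=O)O[C@@H]1C(=O)OC
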